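The target is atromentin with one enol hydroxyl acetylated. Everything rests on the bond from quinone carbon C6, the α-carbon of the vinylogous acid C5(OH)=C6–C1(=O), to the second 4-hydroxyphenyl ring. Mono-acetylation of centrosymmetric bromanilic acid makes its two C–Br bonds different: the one on the acetoxy-enone half couples first, while the one on the hydroxy-enone half, an electron-rich bromo-enolate under the coupling conditions, is kept for last. The key step, a Suzuki–Miyaura coupling, exploits exactly this C6–Br flanked by C5–OH and C1=O: it joins 2-acetoxy-3-aryl-6-bromo-5-hydroxy-1,4-benzoquinone with 4-(benzyloxy)phenylboronic acid, acetate and free enol already in place. Hydrogenolysis then frees both phenols.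

Key step: step 3

Remark: the target is achiral; the hydroxyquinone is treated as the 2-acetoxy-5-hydroxy-1,4-quinone tautomer, numbered C1 (C=O), C2 (OAc), C3 (aryl), C4 (C=O), C5 (OH), C6 (aryl).

Step 1
Reactants: 1 bromanilic acid (2,5-dibromo-3,6-dihydroxy-1,4-benzoquinone)
Product: 2 2-acetoxy-3,6-dibromo-5-hydroxy-1,4-benzoquinone
Conditions: i-Pr2NEt (2.0 equiv), AcCl (1.0 equiv, slow addition), CH2Cl2, −40 to 0 °C; cold 1 M HCl wash, used without delay
Reagents that add atoms: acetyl chloride, CC(=O)Cl
Why: O-acylation of the bromanilate dianion with one equivalent of acid chloride (enol ester formation); 1 is centrosymmetric, so only one monoacetate exists, and the dianion should be a much better nucleophile than the mono-anion of 2, which should hold the reaction at the mono stage.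

Step 2
Reactants: 2 2-acetoxy-3,6-dibromo-5-hydroxy-1,4-benzoquinone; 3 4-(benzyloxy)phenylboronic acid
Product: 4 2-acetoxy-3-[4-(benzyloxy)phenyl]-6-bromo-5-hydroxy-1,4-benzoquinone
Conditions: 3 (1.0 equiv), Pd(PPh3)4 (5 mol %), KF (spray-dried, 3.0 equiv), THF, 25–40 °C; cold 1 M HCl work-up
Reagents that add atoms: none
Why: Suzuki–Miyaura coupling: with fluoride as base 2 reacts as its enolate, in which C6–Br belongs to an electron-rich 2-bromo-1,3-dionate and C3–Br to a neutral β-acetoxy enone, so oxidative addition should take place at C3–Br only, while anhydrous KF is mild enough to spare the enol acetate.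

Step 3
Reactants: 4 2-acetoxy-3-[4-(benzyloxy)phenyl]-6-bromo-5-hydroxy-1,4-benzoquinone; 3 4-(benzyloxy)phenylboronic acid
Product: 5 2-acetoxy-3,6-bis[4-(benzyloxy)phenyl]-5-hydroxy-1,4-benzoquinone
Conditions: 3 (1.5 equiv), Pd2(dba)3 (2.5 mol %), SPhos (10 mol %), KF (spray-dried, 3.0 equiv), 1,4-dioxane, 60 °C; cold 1 M HCl work-up
Reagents that add atoms: none
Why: Pd(0)–SPhos inserts into the C6–Br bond of 4 (present as its potassium enolate), the fluoride-activated boronate of 3 transmetalates, and reductive elimination forms the C6–aryl bond (Suzuki–Miyaura coupling). The closest known reaction type is the Suzuki coupling of 3-halo-2-hydroxy-1,4-quinones and of 2,5-dibromo-3,6-dioxygenated benzoquinones with arylboronic acids. No ring is closed and no stereocentre is formed. Site selectivity is not in question because C6–Br is the only carbon–halogen bond left; what the step needs is chemoselectivity for C–C coupling over cleavage of the C2 enol acetate. This should be secured by anhydrous fluoride as the only base and by the enolate form of the substrate, from which loss of the acetyl group would have to give a dianion. The electron-rich biarylphosphine is chosen to speed oxidative addition into the electron-rich bromo-enolate.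

Step 4
Reactants: 5 2-acetoxy-3,6-bis[4-(benzyloxy)phenyl]-5-hydroxy-1,4-benzoquinone
Product: 7 2-acetoxy-5-hydroxy-3,6-bis(4-hydroxyphenyl)-1,4-benzoquinone, via leuco hydroquinone acetate 6 (not isolated)
Conditions: H2 (1 atm), 10% Pd/C, EtOAc–THF, rt; filter under N2; then air, rt
Reagents that add atoms: none
Why: Hydrogenolysis of the two benzyl aryl ethers with concurrent reduction of the quinone, followed by autoxidation of the electron-rich hydroquinone back to the quinone; the aryl acetate of 6 is inert to H2/Pd, and a 1,2-acetyl shift in 6 would be degenerate because it leads to the same quinone after oxidation.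

Compound list
1 | bromanilic acid (2,5-dibromo-3,6-dihydroxy-1,4-benzoquinone) | OC1=C(Br)C(=O)C(O)=C(Br)C1=O | starting material
2 | 2-acetoxy-3,6-dibromo-5-hydroxy-1,4-benzoquinone | CC(=O)OC1=C(Br)C(=O)C(O)=C(Br)C1=O | intermediate
3 | 4-(benzyloxy)phenylboronic acid | OB(O)c1ccc(OCc2ccccc2)cc1 | starting material
4 | 2-acetoxy-3-[4-(benzyloxy)phenyl]-6-bromo-5-hydroxy-1,4-benzoquinone | CC(=O)OC1=C(c2ccc(OCc3ccccc3)cc2)C(=O)C(O)=C(Br)C1=O | intermediate
5 | 2-acetoxy-3,6-bis[4-(benzyloxy)phenyl]-5-hydroxy-1,4-benzoquinone | CC(=O)OC1=C(c2ccc(OCc3ccccc3)cc2)C(=O)C(O)=C(c2ccc(OCc3ccccc3)cc2)C1=O | intermediate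
6 | 2,4,5-trihydroxy-3,6-bis(4-hydroxyphenyl)phenyl acetate (leuco hydroquinone acetate) | CC(=O)Oc1c(-c2ccc(O)cc2)c(O)c(O)c(-c2ccc(O)cc2)c1O | intermediate
7 | 2-acetoxy-5-hydroxy-3,6-bis(4-hydroxyphenyl)-1,4-benzoquinone | CC(=O)OC1=C(c2ccc(O)cc2)C(=O)C(O)=C(c2ccc(O)cc2)C1=O | target

Total step count: 4. Longest linear sequence: 4 steps (1 → 2 → 4 → 5 → 7).

Steps most likely to fail

Step 3 (key step). The enol acetate, an activated vinylogous anhydride, may be cleaved by fluoride or boronate at the temperature needed, because oxidative addition into the electron-rich bromo-enolate is slow. Oxidative homocoupling of the boronic acid with the quinone as oxidant may also compete. Fallback: setting out from 4, the acidic enol would be capped with benzyl 2,2,2-trichloroacetimidate (CH2Cl2, rt; 4 is acidic enough to activate the imidate itself) to give 2-acetoxy-5-(benzyloxy)-3-[4-(benzyloxy)phenyl]-6-bromo-1,4-benzoquinone F1. This neutral bromoquinone, now an ordinary activated vinylogous acyl bromide, should couple with 3 at room temperature (Pd(PPh3)4, KF, THF) to give 2-acetoxy-5-(benzyloxy)-3,6-bis[4-(benzyloxy)phenyl]-1,4-benzoquinone F2. Hydrogenolysis of F2 under the conditions of step 4 would remove all three benzyl groups and come back to the route at 6, and from there at 7.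

Step 2. Discrimination between the two C–Br bonds may erode, giving coupling at C6 or double arylation, and the acetate flanked by bromine is the most labile ester of the route. Fallback: the order of arylation and acetylation would be reversed. Setting out from 1 (in excess) and 3, a Suzuki coupling in the absence of any acetate (Pd(dppf)Cl2, K2CO3, dioxane–H2O, 80 °C) should give 3-[4-(benzyloxy)phenyl]-6-bromo-2,5-dihydroxy-1,4-benzoquinone F3. Its dianion would then be acylated with one equivalent of AcCl (i-Pr2NEt, CH2Cl2, −40 °C). The aryl-substituted dioxo-allyl anion half should be more basic and nucleophilic than the bromo-substituted half, and acylation at either of its oxygens places the acetate next to the aryl group, coming back to the route at 4.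

Step 1. Acetylation may overshoot to the diacetate, and the product may hydrolyse during the aqueous wash. Fallback: setting out from 1, exhaustive acetylation (Ac2O, cat. H2SO4) would give 2,5-diacetoxy-3,6-dibromo-1,4-benzoquinone F4. One equivalent of NaHCO3 in THF–H2O at 0 °C should then remove a single acetyl group, because the first cleavage leaves an anion whose remaining acetate is far less electrophilic, coming back to the route at 2.

Further compounds
F1 | step 3 | 2-acetoxy-5-(benzyloxy)-3-[4-(benzyloxy)phenyl]-6-bromo-1,4-benzoquinone | CC(=O)OC1=C(c2ccc(OCc3ccccc3)cc2)C(=O)C(OCc2ccccc2)=C(Br)C1=O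
F2 | step 3 | 2-acetoxy-5-(benzyloxy)-3,6-bis[4-(benzyloxy)phenyl]-1,4-benzoquinone | CC(=O)OC1=C(c2ccc(OCc3ccccc3)cc2)C(=O)C(OCc2ccccc2)=C(c2ccc(OCc3ccccc3)cc2)C1=O
F3 | step 2 | 3-[4-(benzyloxy)phenyl]-6-bromo-2,5-dihydroxy-1,4-benzoquinone | OC1=C(c2ccc(OCc3ccccc3)cc2)C(=O)C(O)=C(Br)C1=O
F4 | step 1 | 2,5-diacetoxy-3,6-dibromo-1,4-benzoquinone | CC(=O)OC1=C(Br)C(=O)C(OC(C)=O)=C(Br)C1=O
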